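**Plan**
- Retrosynthetic cuts, in order: (i) the ring B–C2 bond of flavanone unit 1 (the 5,7-dihydroxy unit), giving an arylboronic acid and a chromone; (ii) O1''–C2'' and C4''–C4a'' of unit 2 (the 7-methoxy unit) together, which turns its ring C into an aryl cinnamate, an isomer of the flavanone; (iii) the C3'–C8'' biaryl bond.
- Forward order: biaryl (ring B of unit 1 + ring A of unit 2) → cinnamate on the ring-A phenol → one-flask isomerisation closing ring C of unit 2 → boronic acid on ring B → rings A and C of unit 1 added as a chromone → one-pot deprotection.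
- Enabling feature: ring A of unit 2 is a phloroglucinol ring. C4a'' lies ortho to O1'' and O5'' and para to O7'', so O1''–C8a''=C4a'' acts as an O,C-bisnucleophile matched to the acyl carbon (C4'') and β-carbon (C2'') of a cinnamoyl group; C8'' is blocked by ring B and O5'' is capped.
- The 5''-OH/7''-OMe pattern comes from symmetric 3,5-dimethoxyphenol; the peri 5''-methyl ether is removed last by BCl3 chelated to C4''=O.
- Stereochemistry: C2'' (S) from the catalyst-controlled oxa-Michael closure in the key step; C2 (S) from ligand-controlled rhodium 1,4-addition.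

Key step: step 4

Remark: the target SMILES defines no axial chirality, so the biaryl axis (three ortho substituents) is treated as freely rotating. [2-(Benzyloxy)-5-chlorophenyl]boronic acid, (E)-4-acetoxycinnamic acid and 5,7-dihydroxychromone are taken as commercial. Locants with no or one prime refer to unit 1, those with two or three primes to unit 2.

**Step 1**
Reactants: 1 3,5-dimethoxyphenol
Product: 2 2-iodo-3,5-dimethoxyphenol
Conditions: NIS (1.0 equiv), CH2Cl2, −40 → 0 °C
Reagents that add atoms: N-iodosuccinimide, O=C1CCC(=O)N1I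
Why: Electrophilic aromatic iodination: the equivalent C2/C6 positions are ortho to the hydroxyl group, para to a methoxy group and less crowded than C4 between the two methoxy groups, so one equivalent of NIS at low temperature should deliver the 2-iodo isomer.

**Step 2**
Reactants: 2 2-iodo-3,5-dimethoxyphenol; 3 [2-(benzyloxy)-5-chlorophenyl]boronic acid
Product: 4 2'-(benzyloxy)-5'-chloro-4,6-dimethoxybiphenyl-2-ol
Conditions: Pd(dppf)Cl2 (5 mol %), K3PO4, 1,4-dioxane–H2O (5:1), 85 °C
Reagents that add atoms: none
Why: Suzuki–Miyaura cross-coupling: dppf-ligated zerovalent palladium inserts into the C–I bond far faster than into the electron-rich C–Cl bond, so the biaryl bond forms at C2 of the phenol and the chloride is kept as the handle for step 5.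

**Step 3**
Reactants: 4 2'-(benzyloxy)-5'-chloro-4,6-dimethoxybiphenyl-2-ol; 5 (E)-4-acetoxycinnamic acid
Product: 6 2'-(benzyloxy)-5'-chloro-4,6-dimethoxybiphenyl-2-yl (E)-3-(4-acetoxyphenyl)prop-2-enoate
Conditions: DCC (1.2 equiv), DMAP (10 mol %), CH2Cl2, 0 °C → rt
Reagents that add atoms: none
Why: Steglich esterification: the only hydroxyl group of 4 is acylated through the DMAP-activated O-acylisourea of 5, which places the cinnamoyl unit on the oxygen that becomes O1''.

**Step 4**
Reactants: 6 2'-(benzyloxy)-5'-chloro-4,6-dimethoxybiphenyl-2-yl (E)-3-(4-acetoxyphenyl)prop-2-enoate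
Product: 8 (2S)-2-(4-acetoxyphenyl)-8-[2-(benzyloxy)-5-chlorophenyl]-5,7-dimethoxychroman-4-one, via chalcone 7 (not isolated)
Conditions: Sc(OTf)3 (5 mol %), PhMe–ClCH2CH2Cl (4:1), 70 °C; then, same flask, −10 °C → rt, 9-amino-9-deoxy-epi-quinidine-derived 3,5-bis(trifluoromethyl)phenyl thiourea (20 mol %, in excess over scandium)
Reagents that add atoms: none
Why: Proposed new method: Sc(OTf)3 activates the very electron-rich aryl ester so that the cinnamoyl group leaves O1'' and re-enters at C4a'' (Fries-type 1,3-O→C acyl shift, C4''–C4a'' bond) to give the hydrogen-bonded 2'-hydroxychalcone 7, and the bifunctional amine–thiourea added next binds the enone carbonyl through its two N–H bonds while its quinuclidine nitrogen deprotonates the phenol, which adds to the β-carbon (oxa-Michael, O1''–C2'' bond). The closest known reaction types are the Lewis-acid Fries rearrangement of aryl cinnamates to 2'-hydroxychalcones and the amine–thiourea-catalysed enantioselective oxa-Michael cyclisation of 2'-hydroxychalcones that carry an α-ester activating group; merging them in one flask on a chalcone without that group is the untested element, and it is reasonable because the phenol is acidified by the ortho carbonyl and the acetoxy-substituted enone is a better acceptor than a 4-alkoxy one. The pyranone ring closes in the 6-endo-trig mode. C2'' is the only new stereocentre and is set by the catalyst, whose quinidine-derived scaffold should expose the Si face of the β-carbon to O1'' and so give 2S (the quinine-derived pseudoenantiomer is held in reserve for the opposite sense); 6 is achiral, so there is no substrate bias. The step needs three selectivities, each secured by the substrate: among the positions ortho to O1'' the acyl group can enter only at C4a'' because the other one carries ring B, and the chelated ortho-hydroxy ketone is the thermodynamic sink relative to the para position between the two methoxy groups; only O1'' can close the ring because O5'' is a methyl ether; and the acyl shift is favoured over conjugate hydroarylation (4-aryl-dihydrocoumarin formation) because the acetate makes the β-aryl group electron-poor, which also keeps the C2''–O1'' bond from ionising. Kinetic control is kept by running the closure cold and stopping it before the reverse ring opening can erode the enantiomeric purity.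

**Step 5**
Reactants: 8 (2S)-2-(4-acetoxyphenyl)-8-[2-(benzyloxy)-5-chlorophenyl]-5,7-dimethoxychroman-4-one
Product: 10 {4-(benzyloxy)-3-[(2S)-2-(4-acetoxyphenyl)-5,7-dimethoxy-4-oxochroman-8-yl]phenyl}boronic acid, via pinacol boronate 9 (not isolated)
Conditions: Pd2(dba)3 (2 mol %), XPhos (8 mol %), B2pin2, KOAc, 1,4-dioxane, 80 °C; then filtration, NaIO4, 0.1 M aq. HCl, THF–H2O, rt
Reagents that add atoms: bis(pinacolato)diboron, CC1(C)OB(OC1(C)C)B1OC(C)(C)C(C)(C)O1; water, O
Why: Miyaura borylation followed by oxidative cleavage of the pinacol ester: XPhos-ligated zerovalent palladium inserts into the aryl chloride, acetate in dioxane is too weak a base to open the flavanone by retro-oxa-Michael reaction, and periodate in dilute acid frees the boronic acid without touching C2'' or the acetate.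

**Step 6**
Reactants: 11 5,7-dihydroxy-4H-chromen-4-one
Product: 12 5,7-bis(benzyloxy)-4H-chromen-4-one
Conditions: BnBr (2.5 equiv), K2CO3, KI (cat.), DMF, 70 °C
Reagents that add atoms: benzyl bromide, BrCc1ccccc1
Why: Williamson ether synthesis: both phenols of 11 are alkylated, the hydrogen-bonded 5-OH needing the excess reagent and warm DMF.

**Step 7**
Reactants: 10 {4-(benzyloxy)-3-[(2S)-2-(4-acetoxyphenyl)-5,7-dimethoxy-4-oxochroman-8-yl]phenyl}boronic acid; 12 5,7-bis(benzyloxy)-4H-chromen-4-one
Product: 13 (2S)-2-(4-acetoxyphenyl)-8-{2-(benzyloxy)-5-[(2S)-5,7-bis(benzyloxy)-4-oxochroman-2-yl]phenyl}-5,7-dimethoxychroman-4-one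
Conditions: [Rh(OH)(cod)]2 (3 mol %), (S)-MeO-F12-BIPHEP [6,6'-dimethoxybiphenyl-2,2'-diylbis(bis(3,4,5-trifluorophenyl)phosphine)] (7 mol %), toluene–H2O (10:1), 30 °C
Reagents that add atoms: none
Why: Rhodium-catalysed asymmetric 1,4-addition of an arylboronic acid to a chromone (Hayashi–Miyaura reaction): the aryl-rhodium species formed by transmetalation to the hydroxo-rhodium complex should add to the Re face of C2 under control of the chiral bisphosphine to set 2S (sense assigned by analogy with cyclic enones, the antipodal ligand being used otherwise), and the base-free medium should leave C2'' and the acetate untouched.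

**Step 8**
Reactants: 13 (2S)-2-(4-acetoxyphenyl)-8-{2-(benzyloxy)-5-[(2S)-5,7-bis(benzyloxy)-4-oxochroman-2-yl]phenyl}-5,7-dimethoxychroman-4-one
Product: 14 (2S)-8-{5-[(2S)-5,7-dihydroxy-4-oxochroman-2-yl]-2-hydroxyphenyl}-5-hydroxy-2-(4-hydroxyphenyl)-7-methoxychroman-4-one (target)
Conditions: BCl3 (10 equiv), C6HMe5 (10 equiv), CH2Cl2, −78 → 20 °C; then MeOH, 0 → 40 °C
Reagents that add atoms: none
Why: Lewis-acid ether cleavage with a cation scavenger: BCl3 should remove the three benzyl groups (benzyl cations trapped by pentamethylbenzene) and, through chelation to C4''=O, only the peri 5''-methyl ether while the 7''-methyl ether stays, and the HCl/MeOH formed on quench methanolyses the aryl acetate, all under acidic conditions that should not epimerise C2 or C2''.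

**Compound list**
1 | 3,5-dimethoxyphenol | COc1cc(O)cc(OC)c1 | starting material
2 | 2-iodo-3,5-dimethoxyphenol | COc1cc(O)c(I)c(OC)c1 | intermediate
3 | [2-(benzyloxy)-5-chlorophenyl]boronic acid | OB(O)c1cc(Cl)ccc1OCc1ccccc1 | starting material
4 | 2'-(benzyloxy)-5'-chloro-4,6-dimethoxybiphenyl-2-ol | COc1cc(O)c(-c2cc(Cl)ccc2OCc2ccccc2)c(OC)c1 | intermediate
5 | (E)-4-acetoxycinnamic acid | CC(=O)Oc1ccc(/C=C/C(=O)O)cc1 | starting material
6 | 2'-(benzyloxy)-5'-chloro-4,6-dimethoxybiphenyl-2-yl (E)-3-(4-acetoxyphenyl)prop-2-enoate | COc1cc(OC(=O)/C=C/c2ccc(OC(C)=O)cc2)c(-c2cc(Cl)ccc2OCc2ccccc2)c(OC)c1 | intermediate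
7 | (E)-3-(4-acetoxyphenyl)-1-[2'-(benzyloxy)-5'-chloro-2-hydroxy-4,6-dimethoxybiphenyl-3-yl]prop-2-en-1-one (chalcone, not isolated) | COc1cc(OC)c(-c2cc(Cl)ccc2OCc2ccccc2)c(O)c1C(=O)/C=C/c1ccc(OC(C)=O)cc1 | intermediate
8 | (2S)-2-(4-acetoxyphenyl)-8-[2-(benzyloxy)-5-chlorophenyl]-5,7-dimethoxychroman-4-one | COc1cc(OC)c2c(c1-c1cc(Cl)ccc1OCc1ccccc1)O[C@H](c1ccc(OC(C)=O)cc1)CC2=O | intermediate
9 | (2S)-2-(4-acetoxyphenyl)-8-[2-(benzyloxy)-5-(4,4,5,5-tetramethyl-1,3,2-dioxaborolan-2-yl)phenyl]-5,7-dimethoxychroman-4-one (pinacol boronate, not isolated) | COc1cc(OC)c2c(c1-c1cc(B3OC(C)(C)C(C)(C)O3)ccc1OCc1ccccc1)O[C@H](c1ccc(OC(C)=O)cc1)CC2=O | intermediate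
10 | {4-(benzyloxy)-3-[(2S)-2-(4-acetoxyphenyl)-5,7-dimethoxy-4-oxochroman-8-yl]phenyl}boronic acid | COc1cc(OC)c2c(c1-c1cc(B(O)O)ccc1OCc1ccccc1)O[C@H](c1ccc(OC(C)=O)cc1)CC2=O | intermediate
11 | 5,7-dihydroxy-4H-chromen-4-one | O=c1ccoc2cc(O)cc(O)c12 | starting material
12 | 5,7-bis(benzyloxy)-4H-chromen-4-one | O=c1ccoc2cc(OCc3ccccc3)cc(OCc3ccccc3)c12 | intermediate
13 | (2S)-2-(4-acetoxyphenyl)-8-{2-(benzyloxy)-5-[(2S)-5,7-bis(benzyloxy)-4-oxochroman-2-yl]phenyl}-5,7-dimethoxychroman-4-one | COc1cc(OC)c2c(c1-c1cc([C@@H]3CC(=O)c4c(OCc5ccccc5)cc(OCc5ccccc5)cc4O3)ccc1OCc1ccccc1)O[C@H](c1ccc(OC(C)=O)cc1)CC2=O | intermediate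
14 | (2S)-8-{5-[(2S)-5,7-dihydroxy-4-oxochroman-2-yl]-2-hydroxyphenyl}-5-hydroxy-2-(4-hydroxyphenyl)-7-methoxychroman-4-one | COc1cc(O)c2c(c1-c1cc([C@@H]3CC(=O)c4c(O)cc(O)cc4O3)ccc1O)O[C@H](c1ccc(O)cc1)CC2=O | target

**Totals**
Total step count: 8. Longest linear sequence: 7 (steps 1, 2, 3, 4, 5, 7, 8).

**Steps most likely to fail**

Step 4 (bears the label). The ring closure may become reversible on the time scale of the reaction, or may start under the Lewis acid before the chiral catalyst is present, so that enantiocontrol is lost. The acyl shift may also be diverted into conjugate hydroarylation or into migration to the para position. The fallback uses known chemistry, sets out from 6 and comes back at 8. TiCl4-mediated Fries rearrangement of 6 (CH2Cl2, 0 °C) and isolation would give chalcone 7. Copper-catalysed asymmetric conjugate borylation (CuCl, NaOt-Bu, a Josiphos-type ligand of the appropriate hand, B2pin2, MeOH, THF) would give the (3R)-β-boryl ketone F1. Oxidation with Me3NO, with retention, would give the (3R)-β-hydroxy ketone F2. Intramolecular Mitsunobu etherification (PPh3, DIAD, toluene, 0 °C) would close O1''–C2'' with inversion and give 8. In this variant the stereocentre is set at carbon by the reagent and the ring is closed irreversibly.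

Step 7. Boron-to-rhodium transfer of the large boronic acid may be slow, so that protodeboronation takes over, and facial selectivity on the electron-rich chromone may be insufficient. The fallback changes the order of ring construction, sets out from 4 and comes back at 13. Miyaura borylation of 4 with B2(OH)4 (Pd2(dba)3, XPhos, KOAc, EtOH, 80 °C; no stereocentre is present yet) would give [4-(benzyloxy)-3-(2-hydroxy-4,6-dimethoxyphenyl)phenyl]boronic acid F3. Rhodium-catalysed addition of this small boronic acid to 12 under the conditions of step 7 would give the flavanone phenol F4. DCC/DMAP esterification with 5 would give the cinnamate F5, and its isomerisation under the conditions of step 4 would give 13. The price is that unit 1 is exposed to the isomerisation conditions.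

Step 8. Benzyl cations may attack the phloroglucinol rings, excess BCl3 may cleave the 7''-methyl ether or the benzylic C2–O1 bonds, and deacetylation may stay incomplete. The fallback stages the deprotection, sets out from 13 and comes back at 14. Hydrogenolysis (H2, Pd/C, EtOAc, rt) would remove the three benzyl groups as toluene without forming cations and give the acetate-protected triphenol F6. BCl3 (3 equiv, CH2Cl2, −78 → 0 °C) would then cleave only the chelated 5''-methyl ether, and the methanol quench would remove the acetate to give 14.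

**Further compounds**
F1 | step 4 | (3R)-3-(4-acetoxyphenyl)-1-[2'-(benzyloxy)-5'-chloro-2-hydroxy-4,6-dimethoxybiphenyl-3-yl]-3-(4,4,5,5-tetramethyl-1,3,2-dioxaborolan-2-yl)propan-1-one | COc1cc(OC)c(-c2cc(Cl)ccc2OCc2ccccc2)c(O)c1C(=O)C[C@@H](B1OC(C)(C)C(C)(C)O1)c1ccc(OC(C)=O)cc1
F2 | step 4 | (3R)-3-(4-acetoxyphenyl)-1-[2'-(benzyloxy)-5'-chloro-2-hydroxy-4,6-dimethoxybiphenyl-3-yl]-3-hydroxypropan-1-one | COc1cc(OC)c(-c2cc(Cl)ccc2OCc2ccccc2)c(O)c1C(=O)C[C@@H](O)c1ccc(OC(C)=O)cc1
F3 | step 7 | [4-(benzyloxy)-3-(2-hydroxy-4,6-dimethoxyphenyl)phenyl]boronic acid | COc1cc(O)c(-c2cc(B(O)O)ccc2OCc2ccccc2)c(OC)c1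
F4 | step 7 | (2S)-5,7-bis(benzyloxy)-2-[4-(benzyloxy)-3-(2-hydroxy-4,6-dimethoxyphenyl)phenyl]chroman-4-one | COc1cc(O)c(-c2cc([C@@H]3CC(=O)c4c(OCc5ccccc5)cc(OCc5ccccc5)cc4O3)ccc2OCc2ccccc2)c(OC)c1
F5 | step 7 | 2'-(benzyloxy)-5'-[(2S)-5,7-bis(benzyloxy)-4-oxochroman-2-yl]-4,6-dimethoxybiphenyl-2-yl (E)-3-(4-acetoxyphenyl)prop-2-enoate | COc1cc(OC(=O)/C=C/c2ccc(OC(C)=O)cc2)c(-c2cc([C@@H]3CC(=O)c4c(OCc5ccccc5)cc(OCc5ccccc5)cc4O3)ccc2OCc2ccccc2)c(OC)c1
F6 | step 8 | (2S)-2-(4-acetoxyphenyl)-8-{5-[(2S)-5,7-dihydroxy-4-oxochroman-2-yl]-2-hydroxyphenyl}-5,7-dimethoxychroman-4-one | COc1cc(OC)c2c(c1-c1cc([C@@H]3CC(=O)c4c(O)cc(O)cc4O3)ccc1O)O[C@H](c1ccc(OC(C)=O)cc1)CC2=O
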